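**Plan**
- Retrosynthetic cuts, in order: the three O–benzyl bonds on the flavone; C3–C4 and C2–H of ring C; the C3′–C8″ biaryl bond; the C2=C3 π-bond (as H–Br) and the O1–C2 ether bond.
- Enabling feature: C4 of ring C is bonded to C4a of ring A, which lies between C5–OH and C8a–O1, and O1 is bonded to C2, which carries ring B and one hydrogen. Ring C is therefore what a salicylaldehyde gives when its formyl C–H adds across a 1-arylvinyl group held on its second ortho oxygen.
- Forward order: rings A and B are joined through O1 (Mitsunobu, then E2 to the enol ether). Ring B is borylated and coupled to C8″ of iodinated tri-O-benzylapigenin. Ring C closes next, and debenzylation ends the route.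
- Stereochemistry: C2 (S) is the only stereocentre. It is set in the ring-C closure by the chiral bisphosphine on rhodium and is not touched afterwards.

Key step: step 8

Remark: the C3′–C8″ axis carries three ortho substituents and is treated as freely rotating, so no axial descriptor is carried.

**Step 1**
Reactants: 1 apigenin
Product: 2 5,7-bis(benzyloxy)-2-[4-(benzyloxy)phenyl]-4H-chromen-4-one
Conditions: BnBr (5 equiv), K2CO3, KI (cat.), DMF, 90 °C
Reagents that add atoms: benzyl bromide, BrCc1ccccc1
Why: Williamson etherification under forcing conditions should also alkylate the chelated 5-OH, which is needed so that the iodination in step 2 goes to C8 and not ortho to a free phenol at C6.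

**Step 2**
Reactants: 2 5,7-bis(benzyloxy)-2-[4-(benzyloxy)phenyl]-4H-chromen-4-one
Product: 3 5,7-bis(benzyloxy)-2-[4-(benzyloxy)phenyl]-8-iodo-4H-chromen-4-one
Conditions: NIS (1.1 equiv), TFA (0.3 equiv), MeCN–CH2Cl2, 0 °C to rt, dark
Reagents that add atoms: N-iodosuccinimide, O=C1CCC(=O)N1I
Why: Electrophilic aromatic iodination of a fully O-alkylated 5,7-dioxygenated flavone should take place at C8, the ring-A position flanked by O7 and the ring oxygen, rather than at C6 between two benzyloxy groups.

**Step 3**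
Reactants: 4 2-bromo-1-(3-bromo-4-methoxyphenyl)ethan-1-one
Product: 5 rac-2-bromo-1-(3-bromo-4-methoxyphenyl)ethan-1-ol
Conditions: NaBH4, MeOH, 0 °C; aq. NH4Cl quench
Reagents that add atoms: none
Why: Borohydride reduction of an α-bromo ketone at 0 °C with a mildly acidic quench should stop at the bromohydrin, whose racemic centre is erased in step 5.

**Step 4**
Reactants: 5 rac-2-bromo-1-(3-bromo-4-methoxyphenyl)ethan-1-ol; 6 2,6-dihydroxy-4-methoxybenzaldehyde (1.5 equiv)
Product: 7 rac-2-[2-bromo-1-(3-bromo-4-methoxyphenyl)ethoxy]-6-hydroxy-4-methoxybenzaldehyde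
Conditions: PPh3, DIAD (added last), THF, 0 °C to rt
Reagents that add atoms: none
Why: Mitsunobu etherification, in which one of the two equivalent acidic phenols displaces the activated benzylic oxygen, while the remaining OH stays hydrogen-bonded to the aldehyde and so resists a second alkylation.

**Step 5**
Reactants: 7 rac-2-[2-bromo-1-(3-bromo-4-methoxyphenyl)ethoxy]-6-hydroxy-4-methoxybenzaldehyde
Product: 8 2-{[1-(3-bromo-4-methoxyphenyl)ethenyl]oxy}-6-hydroxy-4-methoxybenzaldehyde
Conditions: KOtBu (2.2 equiv), THF, −20 to 0 °C; pH 7 buffer work-up, Et3N-washed silica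
Reagents that add atoms: none
Why: E2 dehydrobromination, where the only hydrogen β to bromine is the benzylic, oxygen-bearing C–H, so loss of HBr can only give the 1,1-disubstituted aryl enol ether, and the phenoxide formed first makes the aryloxy group a poor leaving group.

**Step 6**
Reactants: 8 2-{[1-(3-bromo-4-methoxyphenyl)ethenyl]oxy}-6-hydroxy-4-methoxybenzaldehyde
Product: 9 2-hydroxy-4-methoxy-6-({1-[4-methoxy-3-(4,4,5,5-tetramethyl-1,3,2-dioxaborolan-2-yl)phenyl]ethenyl}oxy)benzaldehyde
Conditions: B2pin2, Pd(dppf)Cl2 (5 mol %), KOAc, 1,4-dioxane, 85 °C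
Reagents that add atoms: bis(pinacolato)diboron, CC1(C)OB(OC1(C)C)B1OC(C)(C)C(C)(C)O1
Why: Miyaura borylation of an aryl bromide, in which the weak acetate base should leave the aldehyde, the phenol and the enol ether alone.

**Step 7**
Reactants: 9 the pinacol boronate (1.2 equiv); 3 5,7-bis(benzyloxy)-2-[4-(benzyloxy)phenyl]-8-iodo-4H-chromen-4-one
Product: 10 2-{[1-(3-{5,7-bis(benzyloxy)-2-[4-(benzyloxy)phenyl]-4-oxo-4H-chromen-8-yl}-4-methoxyphenyl)ethenyl]oxy}-6-hydroxy-4-methoxybenzaldehyde
Conditions: Pd(OAc)2 (5 mol %), SPhos (10 mol %), K3PO4, toluene–H2O, 80 °C; neutral work-up, Et3N-washed silica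
Reagents that add atoms: none
Why: Suzuki–Miyaura coupling of an 8-iodoflavone with an ortho-methoxyarylboron partner, the pairing used for 3′,8″-linked biflavones, with a bulky electron-rich biarylphosphine to carry the doubly ortho-flanked C8″ centre through transmetalation and reductive elimination.

**Step 8**
Reactants: 10 the aryl 1-arylvinyl ether of the salicylaldehyde
Product: 11 (2S)-2-(3-{5,7-bis(benzyloxy)-2-[4-(benzyloxy)phenyl]-4-oxo-4H-chromen-8-yl}-4-methoxyphenyl)-5-hydroxy-7-methoxy-2,3-dihydro-4H-chromen-4-one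
Conditions: [Rh(cod)2]BF4 (5 mol %), DTBM-SEGPHOS (5.5 mol %; the antipode that gives the 2S configuration), degassed 1,2-dichloroethane, 60 °C, argon, no base
Reagents that add atoms: none
Why: Proposed new method: the cationic monovalent rhodium–bisphosphine fragment binds the electron-rich enol ether and adds oxidatively into the formyl C–H, which the O–H···O=C hydrogen bond of the neutral 6-OH (future 5-OH) keeps turned toward the alkene; hydride then goes to the aryl- and oxygen-bearing alkene carbon (future C2) and rhodium to the CH2 terminus, giving a seven-membered acyl–alkyl rhodacycle of trivalent rhodium whose C–C reductive elimination forms C3–C4. The closest known reactions are rhodium–bisphosphine enantioselective endo-hydroacylations of 1,1-disubstituted alkenes in ortho-allylbenzaldehydes and N-vinylindole-2-carbaldehydes, and hydroacylations tethered through an ortho ether oxygen; an aryl 1-arylvinyl ether has not served as the alkene. Ring C closes in a formal 6-endo-trig mode, both alkene carbons ending inside the ring. C2 is set by the chiral bisphosphine, which decides the alkene face that receives hydride; the first run shows which enantiomer of DTBM-SEGPHOS delivers the 2S sense. The step needs six-ring over five-ring closure, which the substrate secures because hydride delivery to the CH2 terminus would leave a tertiary, benzylic alkyl rhodium that reverts by β-hydride elimination faster than it couples, and it needs coupling to outrun decarbonylation, which the two ortho substituents flanking the acyl group and the alkene held on O1 favour. Base is left out because a rhodium-bound phenoxide would hold the metal on the flank away from the alkene, and acid is excluded because it would close the enol ether onto the aldehyde toward a flavylium ion.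

**Step 9**
Reactants: 11 the (2S)-flavanone–flavone tribenzyl ether
Product: 12 (2S)-2-{3-[5,7-dihydroxy-2-(4-hydroxyphenyl)-4-oxo-4H-chromen-8-yl]-4-methoxyphenyl}-5-hydroxy-7-methoxy-2,3-dihydro-4H-chromen-4-one
Conditions: H2 (1 atm), Pd/C (10 wt %), THF–MeOH, rt, stopped at full debenzylation
Reagents that add atoms: none
Why: Hydrogenolysis of aryl benzyl ethers over palladium at 1 atm should be much faster than reduction of the flavone C2″=C3″ bond, the C4 aryl ketone or the C2–O1 bond, and the neutral medium leaves C2 configurationally intact.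

**Compound list**
1 | apigenin | O=c1cc(-c2ccc(O)cc2)oc2cc(O)cc(O)c12 | starting material
2 | 5,7-bis(benzyloxy)-2-[4-(benzyloxy)phenyl]-4H-chromen-4-one | O=c1cc(-c2ccc(OCc3ccccc3)cc2)oc2cc(OCc3ccccc3)cc(OCc3ccccc3)c12 | intermediate
3 | 5,7-bis(benzyloxy)-2-[4-(benzyloxy)phenyl]-8-iodo-4H-chromen-4-one | O=c1cc(-c2ccc(OCc3ccccc3)cc2)oc2c(I)c(OCc3ccccc3)cc(OCc3ccccc3)c12 | intermediate
4 | 2-bromo-1-(3-bromo-4-methoxyphenyl)ethan-1-one | COc1ccc(C(=O)CBr)cc1Br | starting material
5 | rac-2-bromo-1-(3-bromo-4-methoxyphenyl)ethan-1-ol | COc1ccc(C(O)CBr)cc1Br | intermediate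
6 | 2,6-dihydroxy-4-methoxybenzaldehyde | COc1cc(O)c(C=O)c(O)c1 | starting material
7 | rac-2-[2-bromo-1-(3-bromo-4-methoxyphenyl)ethoxy]-6-hydroxy-4-methoxybenzaldehyde | COc1cc(O)c(C=O)c(OC(CBr)c2ccc(OC)c(Br)c2)c1 | intermediate
8 | 2-{[1-(3-bromo-4-methoxyphenyl)ethenyl]oxy}-6-hydroxy-4-methoxybenzaldehyde | COc1cc(O)c(C=O)c(OC(=C)c2ccc(OC)c(Br)c2)c1 | intermediate
9 | 2-hydroxy-4-methoxy-6-({1-[4-methoxy-3-(4,4,5,5-tetramethyl-1,3,2-dioxaborolan-2-yl)phenyl]ethenyl}oxy)benzaldehyde | COc1cc(O)c(C=O)c(OC(=C)c2ccc(OC)c(B3OC(C)(C)C(C)(C)O3)c2)c1 | intermediate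
10 | 2-{[1-(3-{5,7-bis(benzyloxy)-2-[4-(benzyloxy)phenyl]-4-oxo-4H-chromen-8-yl}-4-methoxyphenyl)ethenyl]oxy}-6-hydroxy-4-methoxybenzaldehyde | COc1cc(O)c(C=O)c(OC(=C)c2ccc(OC)c(-c3c(OCc4ccccc4)cc(OCc4ccccc4)c4c(=O)cc(-c5ccc(OCc6ccccc6)cc5)oc34)c2)c1 | intermediate
11 | (2S)-2-(3-{5,7-bis(benzyloxy)-2-[4-(benzyloxy)phenyl]-4-oxo-4H-chromen-8-yl}-4-methoxyphenyl)-5-hydroxy-7-methoxy-2,3-dihydro-4H-chromen-4-one | COc1cc(O)c2c(c1)O[C@H](c1ccc(OC)c(-c3c(OCc4ccccc4)cc(OCc4ccccc4)c4c(=O)cc(-c5ccc(OCc6ccccc6)cc5)oc34)c1)CC2=O | intermediate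
12 | (2S)-2-{3-[5,7-dihydroxy-2-(4-hydroxyphenyl)-4-oxo-4H-chromen-8-yl]-4-methoxyphenyl}-5-hydroxy-7-methoxy-2,3-dihydro-4H-chromen-4-one | COc1cc(O)c2c(c1)O[C@H](c1ccc(OC)c(-c3c(O)cc(O)c4c(=O)cc(-c5ccc(O)cc5)oc34)c1)CC2=O | target

**Step count**
Total: 9 steps. Longest linear sequence: 7 steps (4 → 5 → 7 → 8 → 9 → 10 → 11 → 12).

**Steps most likely to fail**

Step 8 (Proposed new method). What may go wrong:
- decarbonylation of the acyl rhodium hydride, with the catalyst arrested as a carbonyl complex;
- hydride delivery to the CH2 terminus followed by five-ring closure;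
- weak facial discrimination between the aryl and aryloxy substituents of the alkene;
- acid-triggered closure of the enol ether onto the aldehyde.

Fallback with known chemistry, setting out from 3 and returning at 11. Suzuki–Miyaura coupling of 3 with (5-chloro-2-methoxyphenyl)boronic acid (Pd(PPh3)4, Na2CO3, DME–H2O, 85 °C, a catalyst that leaves the C–Cl bond alone) should give 5,7-bis(benzyloxy)-2-[4-(benzyloxy)phenyl]-8-(5-chloro-2-methoxyphenyl)-4H-chromen-4-one F1. Borylation of the chloride (Pd(OAc)2, XPhos, B2(OH)4, KOAc, EtOH, 80 °C) should give (3-{5,7-bis(benzyloxy)-2-[4-(benzyloxy)phenyl]-4-oxo-4H-chromen-8-yl}-4-methoxyphenyl)boronic acid F2. Asymmetric conjugate addition of F2 to 5-hydroxy-7-methoxy-4H-chromen-4-one (Pd(OCOCF3)2, the t-BuPyOx antipode that leads to 2S, NH4PF6, H2O, 1,2-dichloroethane, 60 °C) then forms the C2–C1′ bond on a ready-made ring C and returns to the route at 11.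

Step 4. What may go wrong: ionisation of the activated, para-methoxy-stabilised benzylic oxygen, leading to C-alkylation of the electron-rich ring A, and sluggish reaction of the hydrogen-bonded phenol.

Fallback, setting out from 6 and returning at 8. O-Acylation with 3-bromo-4-methoxybenzoyl chloride (Et3N, CH2Cl2, 0 °C) should give 2-formyl-3-hydroxy-5-methoxyphenyl 3-bromo-4-methoxybenzoate F3. Masking of the aldehyde (1,2-bis(trimethylsilyloxy)ethane, TMSOTf cat., CH2Cl2, −78 °C) should give 2-(1,3-dioxolan-2-yl)-3-hydroxy-5-methoxyphenyl 3-bromo-4-methoxybenzoate F4. Petasis methylenation of the aryl ester with excess Cp2TiMe2 (toluene–THF, 65 °C; the free phenol uses up one equivalent and returns on work-up) should give 3-{[1-(3-bromo-4-methoxyphenyl)ethenyl]oxy}-2-(1,3-dioxolan-2-yl)-5-methoxyphenol F5. Release of the very labile, trioxygenated aryl acetal with PPTS in wet acetone at 0 °C should spare the aryl enol ether and return to the route at 8.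

Step 7. What may go wrong: slow transmetalation at the doubly ortho-flanked C8″–palladium centre, so that protodeboronation of 9 and deiodination of 3 win during prolonged heating with aqueous base.

Fallback, setting out from 8 and returning at 10. Stannylation of the aryl bromide (Me3SnSnMe3, Pd(PPh3)4, toluene, 100 °C) should give 2-hydroxy-4-methoxy-6-({1-[4-methoxy-3-(trimethylstannyl)phenyl]ethenyl}oxy)benzaldehyde F6. Base-free Stille coupling of F6 with 3 (Pd(PPh3)4, CuI, CsF, DMF, 45 °C) returns to the route at 10.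

**Further compounds**
F1 | step 8 | 5,7-bis(benzyloxy)-2-[4-(benzyloxy)phenyl]-8-(5-chloro-2-methoxyphenyl)-4H-chromen-4-one | COc1ccc(Cl)cc1-c1c(OCc2ccccc2)cc(OCc2ccccc2)c2c(=O)cc(-c3ccc(OCc4ccccc4)cc3)oc12
F2 | step 8 | (3-{5,7-bis(benzyloxy)-2-[4-(benzyloxy)phenyl]-4-oxo-4H-chromen-8-yl}-4-methoxyphenyl)boronic acid | COc1ccc(B(O)O)cc1-c1c(OCc2ccccc2)cc(OCc2ccccc2)c2c(=O)cc(-c3ccc(OCc4ccccc4)cc3)oc12
F3 | step 4 | 2-formyl-3-hydroxy-5-methoxyphenyl 3-bromo-4-methoxybenzoate | COc1cc(O)c(C=O)c(OC(=O)c2ccc(OC)c(Br)c2)c1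
F4 | step 4 | 2-(1,3-dioxolan-2-yl)-3-hydroxy-5-methoxyphenyl 3-bromo-4-methoxybenzoate | COc1cc(O)c(C2OCCO2)c(OC(=O)c2ccc(OC)c(Br)c2)c1
F5 | step 4 | 3-{[1-(3-bromo-4-methoxyphenyl)ethenyl]oxy}-2-(1,3-dioxolan-2-yl)-5-methoxyphenol | COc1cc(O)c(C2OCCO2)c(OC(=C)c2ccc(OC)c(Br)c2)c1
F6 | step 7 | 2-hydroxy-4-methoxy-6-({1-[4-methoxy-3-(trimethylstannyl)phenyl]ethenyl}oxy)benzaldehyde | COc1cc(O)c(C=O)c(OC(=C)c2ccc(OC)c([Sn](C)(C)C)c2)c1
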